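**Plan**

1. Numbering (chamigrane): ring B = C1–C5 plus spiro C6 (C2 bears Cl, C3 bears Br and methyl C15); ring A = C6–C11 (C7 bears methylene C14, C10 bears Br, C11 is CMe2). "15-nor" marks intermediates that still lack C15.
2. Retrosynthesis: C2–Cl and C3–Br go back through a chlorohydrin and an epoxide to a C2=C3 alkene; C15 and the ring B oxidation level go back to a spiro cyclohexadienone with C3=O; the C6–C7 bond is cut by a dearomative 6-exo-dig cyclization of a para-substituted phenol onto a terminal alkyne; the C6–C11 bond is cut by a Friedel–Crafts step; C10–Br goes back to an epoxide of 6-methylhept-5-en-1-yne.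
3. Forward: the C7–C11 chain is made first and joined to phenol (the six ring B carbons); ring A is then closed on the arene, which gives the spiro centre, the methylene and the dienone in one step; ring B is finally reduced, desymmetrized and halogenated.
4. Enabling feature: C6 is para to C3 in ring B and C3 carries a heteroatom in the target, so ring B can start as a phenol whose oxygen (at C3) makes the ipso carbon C6 nucleophilic; the C7=C14 methylene is the footprint of a terminal alkyne held five atoms from C6 by the C11 gem-dimethyl tether.
5. Stereochemistry: C10 comes from a Shi epoxide opened with inversion by bromide; C6 becomes stereogenic only when the two ring B arms are differentiated and is set by a chiral lithium amide; C2 and C3 follow from anti additions and inversions on ring B faces defined by axial C7.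

Key step: step 5

Remark: ring B of the spiro intermediates is assumed to prefer the chair (or half-chair) with C11 equatorial and C7 axial; "C7 face" and "C11 face" name the two faces of ring B, and in the target Cl (C2) and C15 lie on the C11 face while Br (C3) lies on the C7 face.

**Route**

Step 1
Reactants: 1 5-bromo-2-methylpent-2-ene
Product: 2 6-methylhept-5-en-1-yne
Conditions: LiC≡CH·H2NCH2CH2NH2, DMSO, 10 → 25 °C
Reagents that add atoms: lithium acetylide ethylenediamine complex, [Li]C#C.NCCN
Why: SN2 alkylation of an acetylide by an unhindered primary bromide in a dipolar aprotic solvent; no stereocentre is formed.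

Step 2
Reactants: 2 6-methylhept-5-en-1-yne
Product: 3 (3R)-3-(but-3-yn-1-yl)-2,2-dimethyloxirane
Conditions: D-fructose-derived ketone catalyst of the Shi epoxidation (30 mol %), KHSO5, K2CO3, Bu4NHSO4, MeCN/CH2(OMe)2/aq. Na2B4O7 buffer (pH 10.5), 0 °C
Reagents that add atoms: potassium peroxymonosulfate, [K+].[O-]S(=O)(=O)OO
Why: Shi epoxidation of a trisubstituted alkene, in which the chiral dioxirane should deliver oxygen to one enantioface through the spiro transition state and set C10 as (R); the terminal alkyne is not oxidized under the buffered conditions.

Step 3
Reactants: 3 (3R)-3-(but-3-yn-1-yl)-2,2-dimethyloxirane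
Product: 4 (3S)-3-bromo-2-methylhept-6-yn-2-ol
Conditions: Li2NiBr4, THF, 0 → 25 °C; then H2O
Reagents that add atoms: dilithium tetrabromonickelate, [Li+].[Li+].Br[Ni-2](Br)(Br)Br
Why: regioselective SN2 opening of a trisubstituted epoxide by soft bromide at the less substituted carbon, which inverts C10 to (S) and leaves the tertiary alcohol as the later leaving group.

Step 4
Reactants: 4 (3S)-3-bromo-2-methylhept-6-yn-2-ol; 5 phenol
Product: 6 4-[(3S)-3-bromo-2-methylhept-6-yn-2-yl]phenol
Conditions: phenol (5 equiv), TfOH (5 mol %), (CF3)2CHOH, 0 → 25 °C
Reagents that add atoms: none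
Why: Friedel–Crafts alkylation in which ionization of the tertiary alcohol is assisted by the neighbouring bromine (bridged bromonium ion) and phenol attacks the tertiary carbon para to OH, so the C10–Br bond is never broken and (S) is kept; the bulky electrophile and excess phenol favour para monoalkylation over capture by the weakly nucleophilic alkyne.

Step 5
Reactants: 6 4-[(3S)-3-bromo-2-methylhept-6-yn-2-yl]phenol
Product: 7 (10S)-10-bromo-15-norchamigra-1,4,7(14)-trien-3-one
Conditions: Ph3PAuNTf2 (5 mol %), CH2Cl2, 25 °C
Reagents that add atoms: none
Why: Cationic monovalent gold coordinates the terminal alkyne, and the phenol attacks it through its ipso carbon C6 (para to the hydroxyl) at the internal carbon C7, anti to gold; loss of the phenolic proton and protodeauration of the vinylgold then release the cross-conjugated dienone and the C7=C14 methylene. The closest known reaction type is the gold-catalysed dearomative ipso-Friedel–Crafts carbocyclization of para-(alkynylalkyl)phenols to spirocyclohexadienones, known mainly for five-membered rings. Ring A is closed in the 6-exo-dig mode, and the same event turns the arene into ring B. No stereocentre is created: C6 becomes quaternary but carries two identical dienone arms, and C10 is untouched. The step needs ipso rather than ortho attack and exo rather than endo closure; the first is secured by the para hydroxyl (the ortho carbons are meta to it and would have to form a seven-membered ring), the second by Markovnikov polarization of the terminal alkyne, and the gem-dimethyl group at C11 compresses the tether toward C6. Neutral conditions keep the phenol protonated, so the C10 bromide is not displaced by aryl participation.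

Step 6
Reactants: 7 (10S)-10-bromo-15-norchamigra-1,4,7(14)-trien-3-one
Product: 8 (10S)-10-bromo-15-norchamigr-7(14)-en-3-one
Conditions: [(Ph3P)CuH]6, H2O, toluene, 25 °C
Reagents that add atoms: none
Why: conjugate reduction of both enone units by the copper hydride, which should leave the isolated 1,1-disubstituted alkene, the ketone carbonyl and the secondary bromide alone; ring B keeps its mirror plane, so C6 is still not a stereocentre.

Step 7
Reactants: 8 (10S)-10-bromo-15-norchamigr-7(14)-en-3-one
Product: 10 (6R,10S)-10-bromo-15-norchamigra-2,7(14)-dien-3-yl trifluoromethanesulfonate, via lithium enolate 9 (not isolated)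
Conditions: C2-symmetric [PhCH(CH3)]2NH (whichever enantiomer leads to the 6R series), n-BuLi, LiCl, THF, −78 °C; then PhNTf2, −78 → 0 °C
Reagents that add atoms: N-phenylbis(trifluoromethanesulfonimide), O=S(=O)(N(c1ccccc1)S(=O)(=O)C(F)(F)F)C(F)(F)F; n-butyllithium, [Li]CCCC (lithium of intermediate 9 only)
Why: group-selective deprotonation of a conformationally biased 4,4-disubstituted cyclohexanone by a chiral lithium amide, which should remove one of the two axial α-protons (C2 rather than C4) and so create the C6 stereocentre under reagent control, followed by O-triflation of the enolate.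

Step 8
Reactants: 10 (6R,10S)-10-bromo-15-norchamigra-2,7(14)-dien-3-yl trifluoromethanesulfonate
Product: 11 (6R,10S)-10-bromochamigra-2,7(14)-diene
Conditions: MeZnCl, Pd(PPh3)4 (5 mol %), THF, 50 °C
Reagents that add atoms: methylzinc chloride, C[Zn]Cl
Why: Negishi coupling of an enol triflate under zerovalent palladium catalysis, which installs C15 without moving the double bond, so the C6 configuration is kept; the secondary alkyl bromide should not undergo oxidative addition under these conditions.

Step 9
Reactants: 11 (6R,10S)-10-bromochamigra-2,7(14)-diene
Product: 13 (2S,3R,6R,10S)-10-bromo-2,3-epoxychamigr-7(14)-ene, via trans-bromohydrin 12 (not isolated)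
Conditions: NBS, THF/H2O (3:1), 0 °C; then K2CO3, MeOH, 25 °C
Reagents that add atoms: water, O; N-bromosuccinimide, O=C1CCC(=O)N1Br (bromine of intermediate 12 only)
Why: halohydrin formation and base-induced closure, in which Br+ should add to the more electron-rich trisubstituted C2=C3 bond on the face anti to axial C7, water opens anti, and the alkoxide displaces bromide from the rear, so the epoxide oxygen ends on the C7 face (the face a peracid would not reach); either regioisomeric trans-bromohydrin converges on the same epoxide.

Step 10
Reactants: 13 (2S,3R,6R,10S)-10-bromo-2,3-epoxychamigr-7(14)-ene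
Product: 14 (2S,3S,6R,10S)-10-bromo-3-chlorochamigr-7(14)-en-2-ol
Conditions: HCl (1 M in Et2O, 1.2 equiv), CH2Cl2, −78 °C
Reagents that add atoms: hydrogen chloride, Cl
Why: acid-mediated epoxide opening in which chloride attacks tertiary C3 from the unhindered C11 face, a Markovnikov and trans-diaxial opening at once, setting C3–Cl axial and anti to the axial C2–OH; the low temperature should spare the exocyclic alkene.

Step 11
Reactants: 14 (2S,3S,6R,10S)-10-bromo-3-chlorochamigr-7(14)-en-2-ol
Product: 16 (2R,3R,6R,10S)-3,10-dibromo-2-chlorochamigr-7(14)-ene, via C2 triflate 15 (not isolated)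
Conditions: Tf2O, 2,6-di-tert-butyl-4-methylpyridine, CH2Cl2, −78 °C; then Bu4NBr (3 equiv), −78 → −20 °C
Reagents that add atoms: tetrabutylammonium bromide, CCCC[N+](CCCC)(CCCC)CCCC.[Br-]; trifluoromethanesulfonic anhydride, O=S(=O)(OS(=O)(=O)C(F)(F)F)C(F)(F)F (triflyl group of intermediate 15 only)
Why: Proposed new method: the C2 triflate of 15 is axial and antiperiplanar to the axial tertiary C3–Cl bond, so ionization should be assisted by chlorine, which moves to C2 with inversion and forms a chloronium ion bridging C2 and C3 on the C11 face; this unsymmetrical ion carries most of its positive charge at tertiary C3 and should be opened there by bromide from the C7 face, again with inversion, which puts Cl at C2 and Br at C3 trans to each other with C15 on the C11 face, as in 16; the closest known reaction type is substitution of vicinal halohydrin derivatives with neighbouring-halogen participation (retention or 1,2-halogen shift through a halonium ion), and the chloronium ion is the one that Cl+ attack on alkene 11 followed by bromide would give, reached here without mixing an oxidizing chlorine source with bromide.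

**Compound list**

1 | 5-bromo-2-methylpent-2-ene | CC(C)=CCCBr | starting material
2 | 6-methylhept-5-en-1-yne | CC(C)=CCCC#C | intermediate
3 | (3R)-3-(but-3-yn-1-yl)-2,2-dimethyloxirane | C#CCC[C@H]1OC1(C)C | intermediate
4 | (3S)-3-bromo-2-methylhept-6-yn-2-ol | C#CCC[C@H](Br)C(C)(C)O | intermediate
5 | phenol | Oc1ccccc1 | starting material
6 | 4-[(3S)-3-bromo-2-methylhept-6-yn-2-yl]phenol | C#CCC[C@H](Br)C(C)(C)c1ccc(O)cc1 | intermediate
7 | (10S)-10-bromo-15-norchamigra-1,4,7(14)-trien-3-one (spiro cyclohexa-2,5-dienone) | C=C1CC[C@H](Br)C(C)(C)C12C=CC(=O)C=C2 | intermediate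
8 | (10S)-10-bromo-15-norchamigr-7(14)-en-3-one | C=C1CC[C@H](Br)C(C)(C)C12CCC(=O)CC2 | intermediate
9 | lithium (6R,10S)-10-bromo-15-norchamigra-2,7(14)-dien-3-olate | C=C1CC[C@H](Br)C(C)(C)[C@@]12CCC(O[Li])=CC2 | intermediate
10 | (6R,10S)-10-bromo-15-norchamigra-2,7(14)-dien-3-yl trifluoromethanesulfonate | C=C1CC[C@H](Br)C(C)(C)[C@@]12CCC(OS(=O)(=O)C(F)(F)F)=CC2 | intermediate
11 | (6R,10S)-10-bromochamigra-2,7(14)-diene | C=C1CC[C@H](Br)C(C)(C)[C@@]12CCC(C)=CC2 | intermediate
12 | (2R,3R,6R,10S)-2,10-dibromochamigr-7(14)-en-3-ol | C=C1CC[C@H](Br)C(C)(C)[C@@]12CC[C@@](C)(O)[C@H](Br)C2 | intermediate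
13 | (2S,3R,6R,10S)-10-bromo-2,3-epoxychamigr-7(14)-ene (oxygen on the C7 face) | C=C1CC[C@H](Br)C(C)(C)[C@@]12CC[C@@]3(C)O[C@H]3C2 | intermediate
14 | (2S,3S,6R,10S)-10-bromo-3-chlorochamigr-7(14)-en-2-ol | C=C1CC[C@H](Br)C(C)(C)[C@@]12CC[C@](C)(Cl)[C@@H](O)C2 | intermediate
15 | (2S,3S,6R,10S)-10-bromo-3-chlorochamigr-7(14)-en-2-yl trifluoromethanesulfonate | C=C1CC[C@H](Br)C(C)(C)[C@@]12CC[C@](C)(Cl)[C@@H](OS(=O)(=O)C(F)(F)F)C2 | intermediate
16 | (2R,3R,6R,10S)-3,10-dibromo-2-chlorochamigr-7(14)-ene = (2S,6R,8R,9R)-2,9-dibromo-8-chloro-1,1,9-trimethyl-5-methylidenespiro[5.5]undecane | C=C1CC[C@H](Br)C(C)(C)[C@@]12CC[C@@](C)(Br)[C@H](Cl)C2 | target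

**Summary**

Total step count: 11. Longest linear sequence: 11 steps (from 1; phenol 5 enters in step 4).

**Steps most likely to fail**

Step 11 (proposed new method). The chloronium ion may be re-opened by bromide at C2 instead of C3, which returns a 2-bromo-3-chloro pattern without migration, or the C3 cation may lose a proton or be captured by the exocyclic alkene. The fallback uses known chemistry and sets out from chlorohydrin 14. Appel bromination (Ph3P, CBr4, CH2Cl2, 0 °C), which for a β-halo alcohol should proceed through the same bridged ion with net retention at the carbinol carbon, should give the trans-diaxial bromochloride (2S,3S,6R,10S)-2,10-dibromo-3-chlorochamigr-7(14)-ene F1. F1 is then equilibrated by the thermal diaxial-to-diequatorial rearrangement of vicinal dihalides (CHCl3 or MeNO2, 40–80 °C), in which the two halogens exchange carbons, each on its own face. Relief of the 1,3-diaxial contact between the C2 bromine and axial C7 is the expected driving force, though the position of this equilibrium is uncertain. The fallback rejoins the route at target 16.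

Step 9. Br+ transfer may show poor face selectivity or attack the exocyclic alkene, the bromonium ion may be captured across the ring by that alkene, or a trans-diequatorial bromohydrin may close only slowly. The fallback sets out from diene 11 and avoids the halohydrin route. Peracid epoxidation (mCPBA, NaHCO3, CH2Cl2, −20 °C) should attack anti to axial C7 and give (2R,3S,6R,10S)-10-bromo-2,3-epoxychamigr-7(14)-ene F2, with oxygen on the C11 face. Anhydrous HBr (1 equiv, Et2O, −78 °C) should open F2 at tertiary C3 with inversion to give (2R,3R,6R,10S)-3,10-dibromochamigr-7(14)-en-2-ol F3, which already has the C3 configuration of the target. Chlorination of the equatorial C2 alcohol with retention (SOCl2, 1,4-dioxane, internal return mechanism) then leads directly to target 16, bypassing 13, 14 and 15.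

Step 7. The chiral base may not discriminate well enough between the two α-methylene groups across the remote ring, giving both C6 epimers. The fallback sets out from dienone 7 and moves the desymmetrization one step earlier. An ene-reductase of the old yellow enzyme family (NADPH recycling, buffer, 30 °C), chosen from the known enantiocomplementary enzymes so that the C1=C2 bond is kept, should reduce only the C4=C5 bond and give (6R,10S)-10-bromo-15-norchamigra-1,7(14)-dien-3-one F4. Conjugate reduction of F4 with LiBH(s-Bu)3 (THF, −78 °C) and trapping of the resulting enolate with PhNTf2 rejoins the route at enol triflate 10.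

Further compounds
F1 | step 11 | (2S,3S,6R,10S)-2,10-dibromo-3-chlorochamigr-7(14)-ene | C=C1CC[C@H](Br)C(C)(C)[C@@]12CC[C@](C)(Cl)[C@@H](Br)C2
F2 | step 9 | (2R,3S,6R,10S)-10-bromo-2,3-epoxychamigr-7(14)-ene (oxygen on the C11 face) | C=C1CC[C@H](Br)C(C)(C)[C@@]12CC[C@]3(C)O[C@@H]3C2
F3 | step 9 | (2R,3R,6R,10S)-3,10-dibromochamigr-7(14)-en-2-ol | C=C1CC[C@H](Br)C(C)(C)[C@@]12CC[C@@](C)(Br)[C@H](O)C2
F4 | step 7 | (6R,10S)-10-bromo-15-norchamigra-1,7(14)-dien-3-one | C=C1CC[C@H](Br)C(C)(C)[C@@]12CCC(=O)C=C2
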